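**Plan**

- The side chain is numbered from the benzylic carbon C1 to the methyl group C17; C16 is the (S)-carbinol carbon, so the target is 5-[(16S)-16-hydroxyheptadecyl]benzene-1,3-diol. The retrosynthesis first masks the two phenols as benzyl ethers and cuts C7–C8 as a C7=C8 olefin (cross-metathesis of two terminal alkenes). It then cuts C1–C2 (benzylic bromide + alkenyl Grignard) and C14–C15 (epoxide + alkenyl Grignard).
- Forward, no ring is made: the benzene ring is bought with both oxygens in place. The chain is joined at C1–C2 and at C14–C15 in two parallel one-step operations, then at C7=C8, and one hydrogenation saturates the chain and frees the resorcinol.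
- The enabling feature is the unbranched polymethylene chain C1–C15. C7 and C8 are plain CH2 groups, six methylenes (C1–C6) from the benzene ring and seven (C9–C15) from the C16 carbinol. A C7=C8 double bond is therefore a harmless temporary oxidation level: it forms from two unhindered vinyl groups with the C16 hydroxyl unprotected, and the H2/Pd step that removes the benzyl groups also erases it.
- The only stereocentre, C16 (S), is bought as (S)-propylene oxide. The epoxide is opened at its CH2 (which becomes C15), so the C16–O bond is never broken.

Key step: step 3

**Route**

Step 1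
Reactants: 1 1,3-bis(benzyloxy)-5-(bromomethyl)benzene (3,5-bis(benzyloxy)benzyl bromide); 2 7-bromohept-1-ene
Product: 4 1,3-bis(benzyloxy)-5-(oct-7-en-1-yl)benzene, via hept-6-en-1-ylmagnesium bromide 3 (not isolated)
Conditions: 2, Mg, THF, 40 °C; then 1, Li2CuCl4 (3 mol %), THF, −78 → 0 °C; aq. NH4Cl
Reagents that add atoms: none
Why: Kochi-type copper-catalysed Grignard coupling, in which the cuprate formed from 3 should displace the reactive benzylic bromide of 1 faster than halogen–magnesium exchange can occur, the benzyl ethers and the terminal olefin being inert; no stereocentre is formed.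

Step 2
Reactants: 5 (S)-2-methyloxirane ((S)-propylene oxide); 6 8-bromooct-1-ene
Product: 8 (2S)-undec-10-en-2-ol, via oct-7-en-1-ylmagnesium bromide 7 (not isolated)
Conditions: 6, Mg, THF, 40 °C; then CuI (10 mol %), 5, THF, −30 → 0 °C; aq. NH4Cl
Reagents that add atoms: none
Why: Copper-catalysed SN2 opening of a terminal epoxide by a Grignard reagent, in which the cuprate from 7 attacks the unsubstituted CH2 of 5 (the future C15), so the C–O bond at the stereocentre is never broken and the (S) configuration of the epoxide is carried unchanged into 8.

Step 3
Reactants: 4 1,3-bis(benzyloxy)-5-(oct-7-en-1-yl)benzene; 8 (2S)-undec-10-en-2-ol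
Product: 9 (2S)-17-[3,5-bis(benzyloxy)phenyl]heptadec-10-en-2-ol (E/Z mixture)
Conditions: 8 (3 equiv), Grubbs II (5 mol %), 1,4-benzoquinone (10 mol %), CH2Cl2, 40 °C, Ar sparge
Reagents that add atoms: none
Why: Olefin cross-metathesis by the Chauvin mechanism: the ruthenium carbene is loaded by either terminal olefin, and successive [2+2] cycloaddition/cycloreversion through ruthenacyclobutanes joins the internal CH carbon of 4 (C7) to that of 8 (C8) while the two terminal CH2 groups leave as ethene, whose removal in the argon stream drives the equilibrium. The closest known reaction type is the Grubbs-II cross-metathesis of two unhindered monosubstituted (type I) α-olefins that carry remote ethers and free alcohols. No ring is closed and no stereocentre is created; the C7=C8 bond should form as an E/Z mixture, which does not matter because both isomers give the same alkane in step 4, and the C16 stereocentre lies eight carbons from the reacting carbon and is not touched. The step needs cross-coupling over homo-coupling and no migration of the double bonds: the first is secured by the threefold excess of the one-step alkenol 8 (its diol homodimer stays a competent metathesis partner and differs sharply in polarity from the mono-alcohol 9 and from the hydroxyl-free homodimer of 4), the second by benzoquinone, which intercepts ruthenium hydrides and so protects the chain length. Both vinyl groups sit at least six methylenes from the arene, the benzyl ethers and the hydroxyl, so neither chelation of the carbene nor allylic deactivation can slow either partner.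

Step 4
Reactants: 9 (2S)-17-[3,5-bis(benzyloxy)phenyl]heptadec-10-en-2-ol (E/Z mixture)
Product: 10 hansfordiol A, 5-[(16S)-16-hydroxyheptadecyl]benzene-1,3-diol
Conditions: H2 (1 atm), 10 % Pd/C, EtOAc–MeOH, rt
Reagents that add atoms: none
Why: Heterogeneous catalytic hydrogenation combined with O-benzyl hydrogenolysis: palladium should saturate the C7=C8 olefin (both geometric isomers converge) and cleave the two benzylic C–O bonds of the aryl benzyl ethers, while the non-benzylic secondary C16 alcohol and its stereocentre are inert under these conditions.

**Compound list**

1 | 1,3-bis(benzyloxy)-5-(bromomethyl)benzene | BrCc1cc(OCc2ccccc2)cc(OCc2ccccc2)c1 | starting material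
2 | 7-bromohept-1-ene | C=CCCCCCBr | starting material
3 | hept-6-en-1-ylmagnesium bromide | C=CCCCCC[Mg]Br | intermediate
4 | 1,3-bis(benzyloxy)-5-(oct-7-en-1-yl)benzene | C=CCCCCCCc1cc(OCc2ccccc2)cc(OCc2ccccc2)c1 | intermediate
5 | (S)-2-methyloxirane | C[C@H]1CO1 | starting material
6 | 8-bromooct-1-ene | C=CCCCCCCBr | starting material
7 | oct-7-en-1-ylmagnesium bromide | C=CCCCCCC[Mg]Br | intermediate
8 | (2S)-undec-10-en-2-ol | C[C@H](O)CCCCCCCC=C | intermediate
9 | (2S)-17-[3,5-bis(benzyloxy)phenyl]heptadec-10-en-2-ol, E/Z mixture | C[C@H](O)CCCCCCCC=CCCCCCCc1cc(OCc2ccccc2)cc(OCc2ccccc2)c1 | intermediate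
10 | hansfordiol A, 5-[(16S)-16-hydroxyheptadecyl]benzene-1,3-diol | C[C@H](O)CCCCCCCCCCCCCCCc1cc(O)cc(O)c1 | target

**Step count**

Total: 4 steps. Longest linear sequence: 3 steps (step 1 or step 2, then steps 3 and 4).

**Steps most likely to fail**

Step 3. The processes at risk are statistical self-metathesis of each partner in competition with the cross-coupling, and ruthenium-hydride-induced migration of the terminal double bonds before metathesis. Migration would give chain-shortened homologues that can no longer be separated after step 4. The fallback makes the union directional by replacing metathesis with the SN2 alkylation of an acetylide; it sets out from 1 and 5 and comes back to the route at 10. Under the conditions of step 1, 1 is coupled with 6-chlorohexylmagnesium bromide F1 (from 1-bromo-6-chlorohexane, where magnesium inserts into the C–Br bond only) to give 1,3-bis(benzyloxy)-5-(7-chloroheptyl)benzene F2. A Finkelstein exchange (NaI, acetone, reflux) turns it into 1,3-bis(benzyloxy)-5-(7-iodoheptyl)benzene F3. In parallel, 5 is opened at its CH2 by hept-1-yne/n-BuLi/BF3·OEt2 (THF, −78 °C) to give (2S)-dec-4-yn-2-ol F4. The alkyne zipper isomerisation (KH, 1,3-diaminopropane, 0 °C to rt) then moves the triple bond to the chain terminus and gives (2S)-dec-9-yn-2-ol F5; the carbinol centre, present as its alkoxide, should not be epimerised. Double deprotonation of F5 (n-BuLi, 2.1 equiv, THF–DMPU, −78 to 0 °C) and C-alkylation of the acetylide with F3 forms the same C7–C8 bond and gives (2S)-17-[3,5-bis(benzyloxy)phenyl]heptadec-9-yn-2-ol F6. Under the conditions of step 4 the triple bond is saturated and both benzyl ethers are cleaved, which gives 10.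

Step 1. The process at risk is halogen–magnesium exchange at the benzylic bromide followed by Wurtz-type homocoupling, outrunning the copper-catalysed cross-coupling. The fallback reverses the polarity so that the benzylic carbon is the nucleophile; it sets out from 1 and 2 and comes back to the route at 4. Displacement of the bromide of 1 with sodium benzenesulfinate (DMF, rt) gives 1,3-bis(benzyloxy)-5-[(benzenesulfonyl)methyl]benzene F7. Its α-lithio derivative (n-BuLi, THF, −78 °C) is alkylated with 2 (DMPU, −78 °C to rt) to give racemic 1,3-bis(benzyloxy)-5-[1-(benzenesulfonyl)oct-7-en-1-yl]benzene F8. Reductive desulfonylation (Mg, MeOH, cat. HgCl2, rt) cleaves the benzylic C–S bond and gives 4; the benzyl ethers and the terminal olefin should survive.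

Step 2. The processes at risk are competing opening of the epoxide by magnesium bromide (halohydrin formation), attack at the substituted carbon, and evaporative loss of the volatile epoxide. The fallback sets the stereocentre by enzymatic kinetic resolution instead of taking it from the chiral pool; it sets out from 7 and comes back to the route at 8. Addition of 7 to acetaldehyde (THF, −78 to 0 °C) gives racemic undec-10-en-2-ol F9. Acylation with vinyl acetate and immobilised Candida antarctica lipase B (MTBE, rt), run slightly past half conversion, should convert the (R)-enantiomer into (2R)-undec-10-en-2-yl acetate F10 (Kazlauskas rule). The alcohol left unreacted is the (S)-enantiomer 8, which is separated from the acetate by chromatography.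

**Further compounds**

F1 | step 3 | 6-chlorohexylmagnesium bromide | ClCCCCCC[Mg]Br
F2 | step 3 | 1,3-bis(benzyloxy)-5-(7-chloroheptyl)benzene | ClCCCCCCCc1cc(OCc2ccccc2)cc(OCc2ccccc2)c1
F3 | step 3 | 1,3-bis(benzyloxy)-5-(7-iodoheptyl)benzene | ICCCCCCCc1cc(OCc2ccccc2)cc(OCc2ccccc2)c1
F4 | step 3 | (2S)-dec-4-yn-2-ol | C[C@H](O)CC#CCCCCC
F5 | step 3 | (2S)-dec-9-yn-2-ol | C[C@H](O)CCCCCCC#C
F6 | step 3 | (2S)-17-[3,5-bis(benzyloxy)phenyl]heptadec-9-yn-2-ol | C[C@H](O)CCCCCCC#CCCCCCCCc1cc(OCc2ccccc2)cc(OCc2ccccc2)c1
F7 | step 1 | 1,3-bis(benzyloxy)-5-[(benzenesulfonyl)methyl]benzene | O=S(=O)(Cc1cc(OCc2ccccc2)cc(OCc2ccccc2)c1)c1ccccc1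
F8 | step 1 | 1,3-bis(benzyloxy)-5-[1-(benzenesulfonyl)oct-7-en-1-yl]benzene, racemic | C=CCCCCCC(c1cc(OCc2ccccc2)cc(OCc2ccccc2)c1)S(=O)(=O)c1ccccc1
F9 | step 2 | undec-10-en-2-ol, racemic | CC(O)CCCCCCCC=C
F10 | step 2 | (2R)-undec-10-en-2-yl acetate | C[C@@H](OC(C)=O)CCCCCCCC=C
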